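**Plan**
1. Retrosynthesis: the cyclohexene ring is cut first at C1–C2 and C5–C6 (Diels–Alder reaction of a 2'-hydroxychalcone with (E)-β-ocimene), then the enone at Cα=Cβ (aldol with benzaldehyde), then the pyran ring of the chromene at C3=C4 and O1–C8a, last the benzylic C4–C4a bond and the aryl C7–O bond.
2. Enabling feature: in the 2H-chromene, C8a is ortho to C8, the carbon that bears the acyl group. With that carbon carried as a nitrile, a fluorine on C8a is open to SNAr, the benzylic C4 on C4a can carry a phenylsulfonyl group (carbanion stabiliser, then leaving group), and O1–C2(CH3)2–C3 is the skeleton of 2,2-dimethyloxirane.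
3. Forward: symmetric 2,6-difluoro-4-methoxybenzonitrile → one fluorine exchanged for tert-butoxy (masked phenol) → hydroxymethyl, then sulfonylmethyl, at the carbon between F and OMe → one-pot epoxide opening, SNAr and sulfinate elimination close the pyran ring → nitrile to methyl ketone with unmasking of the phenol → chalcone → cyclohexene ring.
4. Helpers and their removal: nitrile (becomes the ketone carbon in step 5), phenylsulfonyl (leaves within the key step), tert-butyl ether (cleaved in step 5).
5. Stereochemistry: all three stereocentres arise in the last step. The E-enone gives trans acyl/phenyl, the endo transition state with the E-diene gives cis acyl/prenyl, and a chiral borate chelated by the 2'-OH and the C=O sets the absolute configuration (1R,2S,6R).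

Key step: step 4

Assumption: the (S)-configured diol ligand is taken to leave open the enone face that leads to the (1R,2S,6R) adduct; if the sense of induction on this substrate is the opposite, the (R)-ligand is used with no other change.
Assumption: (E)-β-ocimene is used as E-enriched commercial material in excess; the Z isomer reaches the s-cis conformation with difficulty and is expected to stay behind.

Step 1
Reactants: 1 2,6-difluoro-4-methoxybenzonitrile
Product: 2 2-tert-butoxy-6-fluoro-4-methoxybenzonitrile
Conditions: KOtBu (1.05 equiv), THF, 0 → 25 °C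
Reagents that add atoms: potassium tert-butoxide, CC(C)(C)[O-].[K+]
Why: Nucleophilic aromatic substitution (SNAr) of one of the two equivalent fluorides ortho to the nitrile should stop at mono-substitution because the new tert-butoxy donor destabilises a second Meisenheimer complex, and the tert-butyl ether then serves as a base-stable mask of the later phenol; no stereocentre is formed.

Step 2
Reactants: 2 2-tert-butoxy-6-fluoro-4-methoxybenzonitrile
Product: 4 6-tert-butoxy-2-fluoro-3-(hydroxymethyl)-4-methoxybenzonitrile, via arylmagnesium chloride 3 (not isolated)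
Conditions: TMPMgCl·LiCl (1.2 equiv), THF, 0 → 25 °C; then (CH2O)n (3 equiv), 25 °C; H2O
Reagents that add atoms: paraformaldehyde (formaldehyde equivalent), C=O
Why: Directed ortho-magnesiation with the hindered magnesium amide should take the ring hydrogen flanked by fluorine and methoxy (the other one lies between methoxy and the bulky tert-butoxy group and has no ortho fluorine), the nitrile tolerates this base, and addition of the arylmagnesium to formaldehyde gives the benzylic alcohol; no stereocentre is formed.

Step 3
Reactants: 4 6-tert-butoxy-2-fluoro-3-(hydroxymethyl)-4-methoxybenzonitrile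
Product: 6 6-tert-butoxy-2-fluoro-4-methoxy-3-[(phenylsulfonyl)methyl]benzonitrile, via benzylic mesylate 5 (not isolated)
Conditions: MsCl, i-Pr2NEt, CH2Cl2, 0 °C; then PhSO2Na, DMF, 25 °C
Reagents that add atoms: sodium benzenesulfinate, [Na+].[O-]S(=O)c1ccccc1
Why: Sulfonylation of the primary benzylic alcohol followed by SN2 displacement through the soft sulfur terminus of the sulfinate (S-alkylation) should give the benzylic sulfone at a temperature at which the aryl fluoride is not attacked; no stereocentre is formed.

Step 4
Reactants: 6 6-tert-butoxy-2-fluoro-4-methoxy-3-[(phenylsulfonyl)methyl]benzonitrile; 7 2,2-dimethyloxirane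
Product: 10 7-tert-butoxy-5-methoxy-2,2-dimethyl-2H-chromene-8-carbonitrile, via potassium alkoxide 8 (not isolated), via 4-sulfonylchromane 9 (not isolated)
Conditions: KOtBu (1.05 equiv), THF–DMPU, 0 °C; 7 (5 equiv), 0 → 45 °C; then KOtBu (1.5 equiv), 45 °C
Reagents that add atoms: none
Why: Proposed new method: the sulfonyl-stabilised benzylic carbanion of 6 should open 2,2-dimethyloxirane at its CH2 carbon (SN2, forming C4–C3), the tertiary alkoxide 8 so released should displace the neighbouring fluoride by intramolecular SNAr through a nitrile-stabilised Meisenheimer complex (forming O1–C8a), and the second charge of KOtBu should expel benzenesulfinate from C4 of 9 with loss of a C3 proton (E2) to give the C3=C4 double bond. The closest known reaction types are the alkylation of α-sulfonyl carbanions with isobutylene oxide, the base-mediated cyclisation of 3-(2-fluoroaryl)propan-1-ols to chromanes, and the Julia-type sequence of sulfone alkylation and sulfinate elimination to styrenes; their merger into one anionic [3+3] annulation is the untested part. The pyran ring closes in a 6-exo-trig mode at the aromatic carbon C8a. No stereocentre survives, because the C4 centre of 8 and 9 is formed racemic and is erased by the elimination, which can only take a C3 hydrogen and so gives one alkene regioisomer. The step needs regioselective epoxide opening, secured by the fully substituted second epoxide carbon, and chemoselective SNAr, secured because the only fluorine sits ortho to both the nitrile and the tether while the other ortho position already carries tert-butoxy. Because 8 is expected to rest largely as its α-sulfonyl carbanion tautomer, the tert-butanol formed in the first deprotonation must act as proton shuttle to supply the alkoxide tautomer that cyclises.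

Step 5
Reactants: 10 7-tert-butoxy-5-methoxy-2,2-dimethyl-2H-chromene-8-carbonitrile
Product: 13 1-(7-hydroxy-5-methoxy-2,2-dimethyl-2H-chromen-8-yl)ethan-1-one, via N-magnesio ketimine 11 (not isolated), via tert-butoxy ketone 12 (not isolated)
Conditions: MeMgBr (3 equiv), toluene–THF, 80 °C; then 2 M aq. HCl, THF, 25 → 40 °C
Reagents that add atoms: methylmagnesium bromide, C[Mg]Br; water, O
Why: Grignard addition to the nitrile stops at the N-magnesio ketimine, so no tertiary alcohol can form, and aqueous acid should hydrolyse the ketimine and then cleave the aryl tert-butyl ether by loss of the tert-butyl cation to give the hydrogen-bonded ortho-hydroxy ketone; no stereocentre is formed.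

Step 6
Reactants: 13 1-(7-hydroxy-5-methoxy-2,2-dimethyl-2H-chromen-8-yl)ethan-1-one; 14 benzaldehyde
Product: 16 (E)-1-(7-hydroxy-5-methoxy-2,2-dimethyl-2H-chromen-8-yl)-3-phenylprop-2-en-1-one, via aldol adduct 15 (not isolated)
Conditions: KOH (aq.), EtOH, 25 °C
Reagents that add atoms: none
Why: Claisen–Schmidt (crossed aldol) condensation of the methyl ketone enolate with non-enolisable benzaldehyde followed by E1cB dehydration of 15 should give the (E)-enone under thermodynamic control, the phenoxide form protecting the chalcone from closure to the flavanone; the carbinol centre of 15 is racemic and is lost.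

Step 7
Reactants: 16 (E)-1-(7-hydroxy-5-methoxy-2,2-dimethyl-2H-chromen-8-yl)-3-phenylprop-2-en-1-one; 17 (E)-β-ocimene [(3E)-3,7-dimethylocta-1,3,6-triene]
Product: 18 (7-hydroxy-5-methoxy-2,2-dimethyl-2H-chromen-8-yl)[(1R,2S,6R)-3-methyl-2-(3-methylbut-2-en-1-yl)-6-phenylcyclohex-3-en-1-yl]methanone
Conditions: (S)-VANOL (20 mol %), BH3·THF (20 mol %), AcOH (20 mol %), THF, 25 °C (catalyst formation); then 16, 17 (4 equiv), 5 Å MS, PhCF3, 25 → 50 °C; neutral work-up
Reagents that add atoms: none
Why: Enantioselective Diels–Alder reaction of a 2'-hydroxychalcone, in which the phenol oxygen and the carbonyl oxygen chelate the chiral borate so that the enone is activated and one of its faces is shielded (absolute configuration at C1, C2 and C6), the E-enone keeps acyl and phenyl trans, the endo transition state with the E-configured diene terminus places the prenyl group cis to the acyl group, and bonding of the unsubstituted diene terminus to the enone β-carbon gives the regiochemistry.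

**Compound list**
1 | 2,6-difluoro-4-methoxybenzonitrile | COc1cc(F)c(C#N)c(F)c1 | starting material
2 | 2-tert-butoxy-6-fluoro-4-methoxybenzonitrile | COc1cc(F)c(C#N)c(OC(C)(C)C)c1 | intermediate
3 | (4-tert-butoxy-3-cyano-2-fluoro-6-methoxyphenyl)magnesium chloride (LiCl complex) | COc1cc(OC(C)(C)C)c(C#N)c(F)c1[Mg]Cl | intermediate
4 | 6-tert-butoxy-2-fluoro-3-(hydroxymethyl)-4-methoxybenzonitrile | COc1cc(OC(C)(C)C)c(C#N)c(F)c1CO | intermediate
5 | (4-tert-butoxy-3-cyano-2-fluoro-6-methoxyphenyl)methyl methanesulfonate | COc1cc(OC(C)(C)C)c(C#N)c(F)c1COS(C)(=O)=O | intermediate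
6 | 6-tert-butoxy-2-fluoro-4-methoxy-3-[(phenylsulfonyl)methyl]benzonitrile | COc1cc(OC(C)(C)C)c(C#N)c(F)c1CS(=O)(=O)c1ccccc1 | intermediate
7 | 2,2-dimethyloxirane (isobutylene oxide) | CC1(C)CO1 | starting material
8 | potassium 4-(4-tert-butoxy-3-cyano-2-fluoro-6-methoxyphenyl)-2-methyl-4-(phenylsulfonyl)butan-2-olate (racemic) | COc1cc(OC(C)(C)C)c(C#N)c(F)c1C(CC(C)(C)[O-])S(=O)(=O)c1ccccc1.[K+] | intermediate
9 | 7-tert-butoxy-5-methoxy-2,2-dimethyl-4-(phenylsulfonyl)chromane-8-carbonitrile (racemic) | COc1cc(OC(C)(C)C)c(C#N)c2OC(C)(C)CC(S(=O)(=O)c3ccccc3)c12 | intermediate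
10 | 7-tert-butoxy-5-methoxy-2,2-dimethyl-2H-chromene-8-carbonitrile | COc1cc(OC(C)(C)C)c(C#N)c2OC(C)(C)C=Cc12 | intermediate
11 | bromomagnesium salt of 1-(7-tert-butoxy-5-methoxy-2,2-dimethyl-2H-chromen-8-yl)ethan-1-imine | COc1cc(OC(C)(C)C)c(C(C)=N[Mg]Br)c2OC(C)(C)C=Cc12 | intermediate
12 | 1-(7-tert-butoxy-5-methoxy-2,2-dimethyl-2H-chromen-8-yl)ethan-1-one | COc1cc(OC(C)(C)C)c(C(C)=O)c2OC(C)(C)C=Cc12 | intermediate
13 | 1-(7-hydroxy-5-methoxy-2,2-dimethyl-2H-chromen-8-yl)ethan-1-one | COc1cc(O)c(C(C)=O)c2OC(C)(C)C=Cc12 | intermediate
14 | benzaldehyde | O=Cc1ccccc1 | starting material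
15 | 3-hydroxy-1-(7-hydroxy-5-methoxy-2,2-dimethyl-2H-chromen-8-yl)-3-phenylpropan-1-one (racemic) | COc1cc(O)c(C(=O)CC(O)c3ccccc3)c2OC(C)(C)C=Cc12 | intermediate
16 | (E)-1-(7-hydroxy-5-methoxy-2,2-dimethyl-2H-chromen-8-yl)-3-phenylprop-2-en-1-one | COc1cc(O)c(C(=O)/C=C/c3ccccc3)c2OC(C)(C)C=Cc12 | intermediate
17 | (E)-β-ocimene, (3E)-3,7-dimethylocta-1,3,6-triene | C=C/C(C)=C/CC=C(C)C | starting material
18 | (7-hydroxy-5-methoxy-2,2-dimethyl-2H-chromen-8-yl)[(1R,2S,6R)-3-methyl-2-(3-methylbut-2-en-1-yl)-6-phenylcyclohex-3-en-1-yl]methanone | COc1cc(O)c(C(=O)[C@@H]2[C@H](CC=C(C)C)C(C)=CC[C@H]2c2ccccc2)c2c1C=CC(C)(C)O2 | target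

**Count and risks**
Total step count: 7. Longest linear sequence: 7 steps (1 → 18).

Steps most likely to fail:

Step 4 (Proposed new method). The hindered, doubly stabilised carbanion may open the epoxide so slowly that tert-butoxide consumes the epoxide or the substrate condenses with itself. Proton transfer may also hold intermediate 8 as its carbanion tautomer, so that ring closure stalls. The fallback uses known chemistry with a different order of bond formation; it sets out from 2 and returns at 10. Magnesiation of 2 with TMPMgCl·LiCl and quenching with I2 should give 6-tert-butoxy-2-fluoro-3-iodo-4-methoxybenzonitrile F1. Sonogashira coupling of this iodide with 2-methylbut-3-yn-2-ol (PdCl2(PPh3)2, CuI, Et3N) should give 6-tert-butoxy-2-fluoro-3-(3-hydroxy-3-methylbut-1-yn-1-yl)-4-methoxybenzonitrile F2. Lindlar semi-hydrogenation (Pd on CaCO3 poisoned with Pb(OAc)2, quinoline, H2) should give (Z)-6-tert-butoxy-2-fluoro-3-(3-hydroxy-3-methylbut-1-en-1-yl)-4-methoxybenzonitrile F3. NaH in DMF should then close the pyran ring by intramolecular SNAr to give 10.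

Step 5. Addition of the Grignard reagent to the doubly ortho-substituted nitrile may be sluggish, and the warm acidic stage may hydrate or dimerise the electron-rich chromene double bond before ketimine hydrolysis and ether cleavage are complete. The fallback sets out from 10 and returns at 13. Reduction with i-Bu2AlH (toluene, −78 °C, Rochelle salt work-up) should give 7-tert-butoxy-5-methoxy-2,2-dimethyl-2H-chromene-8-carbaldehyde F4. Addition of MeMgBr at 0 °C should give racemic 1-(7-tert-butoxy-5-methoxy-2,2-dimethyl-2H-chromen-8-yl)ethan-1-ol F5. Dess–Martin oxidation should give 12, and brief treatment with TFA in CH2Cl2 at 0 °C should cleave the tert-butyl ether to give 13.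

Step 7. Facial discrimination may be poor or turnover slow, because the ring oxygen at the 6'-position crowds the boron chelate, and some exo adduct may form. The fallback replaces catalyst control by resolution; it sets out from 16 and returns at 18. Uncatalysed thermal cycloaddition of 16 with 17 (sealed tube, 150 °C, or high pressure) should give the racemic endo adduct, that is 18 together with its (1S,2R,6S) enantiomer ent-18 F6. Preparative HPLC on a chiral stationary phase should then deliver 18.

**Further compounds**
F1 | step 4 | 6-tert-butoxy-2-fluoro-3-iodo-4-methoxybenzonitrile | COc1cc(OC(C)(C)C)c(C#N)c(F)c1I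
F2 | step 4 | 6-tert-butoxy-2-fluoro-3-(3-hydroxy-3-methylbut-1-yn-1-yl)-4-methoxybenzonitrile | COc1cc(OC(C)(C)C)c(C#N)c(F)c1C#CC(C)(C)O
F3 | step 4 | (Z)-6-tert-butoxy-2-fluoro-3-(3-hydroxy-3-methylbut-1-en-1-yl)-4-methoxybenzonitrile | COc1cc(OC(C)(C)C)c(C#N)c(F)c1/C=C\C(C)(C)O
F4 | step 5 | 7-tert-butoxy-5-methoxy-2,2-dimethyl-2H-chromene-8-carbaldehyde | COc1cc(OC(C)(C)C)c(C=O)c2OC(C)(C)C=Cc12
F5 | step 5 | 1-(7-tert-butoxy-5-methoxy-2,2-dimethyl-2H-chromen-8-yl)ethan-1-ol (racemic) | COc1cc(OC(C)(C)C)c(C(C)O)c2OC(C)(C)C=Cc12
F6 | step 7 | (7-hydroxy-5-methoxy-2,2-dimethyl-2H-chromen-8-yl)[(1S,2R,6S)-3-methyl-2-(3-methylbut-2-en-1-yl)-6-phenylcyclohex-3-en-1-yl]methanone | COc1cc(O)c(C(=O)[C@H]2[C@@H](CC=C(C)C)C(C)=CC[C@@H]2c2ccccc2)c2c1C=CC(C)(C)O2
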